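**Strategy.** The C1=C15 double bond shared by the 14-membered carbocycle and the 2,5-dihydrofuran ring is read as a former alkyne. Its two carbons carry, cis to one another, the ring OCH2 carbon C16 and the oxygen-bearing ring carbon C2. A nickel-catalysed alkylative macrocyclisation of an acyclic ynal, built from (2E,6E)-farnesol with the (7R,8R)-epoxide already in place, closes the carbocycle at C1–C2 and delivers a silylmethyl group (a masked C16 hydroxymethyl) to C15 by syn addition. This creates C2 and the tetrasubstituted alkene in one operation. Tamao oxidation, ether closure and acetylation then complete the target.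

Key step: step 9

**Remarks**
- Numbering: cembrane numbering is used for the target and all macrocycles (C1–C14 carbocycle; C15 the second sp2 carbon of the dihydrofuran; C16 the ring OCH2; C17 the CH2OAc carbon). Acyclic intermediates carry farnesane or chain locants where stated. The target is (2R,7R,8R).
- Assumption: the sense of induction of the chiral phosphoramidite in step 9 cannot be predicted with confidence; the ligand enantiomer that leads to (2R) is to be chosen by experiment.

**Route**

Step 1
Reactants: 1 (2E,6E)-farnesol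
Product: 2 (2E,6E)-farnesyl tert-butyldimethylsilyl (TBS) ether
Conditions: TBSCl, imidazole, DMF, 0 °C to rt
Reagents that add atoms: tert-butyldimethylsilyl chloride, CC(C)(C)[Si](C)(C)Cl
Why: Silyl ether formation at the primary allylic alcohol, which also makes the 2,3-alkene more hindered and electron-poorer than the other two alkenes.

Step 2
Reactants: 2 (2E,6E)-farnesyl TBS ether
Product: 3 (2E,6E,10E)-12-hydroxyfarnesyl TBS ether
Conditions: SeO2 (10 mol %), t-BuOOH, salicylic acid (10 mol %), CH2Cl2, rt
Reagents that add atoms: tert-butyl hydroperoxide, CC(C)(C)OO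
Why: SeO2-catalysed allylic oxidation (ene reaction then 2,3-sigmatropic shift) should attack the most electron-rich terminal trisubstituted alkene and hydroxylate its (E)-methyl group with retention of the (E)-geometry.

Step 3
Reactants: 3 (2E,6E,10E)-12-hydroxyfarnesyl TBS ether
Product: 4 (2E,6E,10E)-12-chlorofarnesyl TBS ether
Conditions: NCS, Me2S, CH2Cl2, −30 to 0 °C
Reagents that add atoms: N-chlorosuccinimide, ClN1C(=O)CCC1=O
Why: Corey–Kim chlorination, in which chloride displaces the alkoxysulfonium ion of the primary allylic alcohol by SN2 without allylic transposition, and the chloride then deactivates the 10,11-alkene.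

Step 4
Reactants: 4 (2E,6E,10E)-12-chlorofarnesyl TBS ether
Product: 5 (2E,6R,7R,10E)-12-chloro-6,7-epoxyfarnesyl TBS ether
Conditions: D-fructose-derived Shi ketone (30 mol %), Oxone (2KHSO5·KHSO4·K2SO4), K2CO3, Bu4NHSO4, MeCN–CH2(OMe)2–aqueous Na2B4O7 buffer, 0 °C
Reagents that add atoms: potassium peroxymonosulfate, [K+].[O-]S(=O)(=O)OO
Why: Shi asymmetric epoxidation (chiral dioxirane, spiro transition state) should select the 6,7-alkene, the only one without an allylic heteroatom, and the D-fructose-derived ketone sets both new stereocentres as 6R,7R (7R,8R in cembrane numbering) under reagent control.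

Step 5
Reactants: 5 (2E,6R,7R,10E)-12-chloro-6,7-epoxyfarnesyl TBS ether
Product: 7 (6E,10R,11R,14E)-16-[(tert-butyldimethylsilyl)oxy]-10,11-epoxy-6,10,14-trimethylhexadeca-6,14-dien-2-yn-1-ol, via lithium acetylide 6 (not isolated)
Conditions: propyne, n-BuLi (2 equiv per propyne), TMEDA, Et2O–hexane, −78 to 0 °C; add 5, THF, −78 to −20 °C; then (CH2O)n, −20 °C to rt; aq NH4Cl
Reagents that add atoms: propyne (used as 1,3-dilithiopropyne), CC#C; paraformaldehyde (as formaldehyde), C=O
Why: SN2 alkylation of the primary allylic chloride by the sp3 terminus of 1,3-dilithiopropyne leaves a lithium acetylide that adds to formaldehyde (acetylide hydroxymethylation), while the trisubstituted epoxide and the silyl ether are inert to organolithiums at low temperature.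

Step 6
Reactants: 7 propargylic alcohol
Product: 8 tert-butyldiphenylsilyl (TBDPS) ether of 7
Conditions: TBDPSCl, imidazole, DMF, rt
Reagents that add atoms: tert-butyldiphenylsilyl chloride, CC(C)(C)[Si](Cl)(c1ccccc1)c1ccccc1
Why: Silyl ether formation; the bulky TBDPS group survives the following steps and makes the C15 alkyne terminus the more hindered and electron-poorer one for step 9.

Step 7
Reactants: 8 bis-silyl ether
Product: 9 (2E,6R,7R,10E)-16-[(tert-butyldiphenylsilyl)oxy]-6,7-epoxy-3,7,11-trimethylhexadeca-2,10-dien-14-yn-1-ol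
Conditions: HF·pyridine, pyridine, THF, 0 °C
Reagents that add atoms: none
Why: Selective desilylation, since pyridine-buffered HF·pyridine cleaves the primary allylic TBS ether far faster than the TBDPS ether and is mild enough for the trisubstituted epoxide.

Step 8
Reactants: 9 allylic alcohol
Product: 10 (2E,6R,7R,10E)-16-[(tert-butyldiphenylsilyl)oxy]-6,7-epoxy-3,7,11-trimethylhexadeca-2,10-dien-14-ynal
Conditions: MnO2, CH2Cl2, rt
Reagents that add atoms: none
Why: MnO2 oxidation is selective for the allylic alcohol and should give the (E)-enal without affecting the epoxide, the alkyne or the silyl ether.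

Step 9
Reactants: 10 epoxy ynal
Product: 12 macrobicyclic siloxane (14-membered carbocycle fused at C1–C2 to a 2,2-dimethyl-1-oxa-2-silacyclohex-4-ene; 2R,7R,8R; C17 as CH2OTBDPS), via zinc alkoxide 11 (not isolated)
Conditions: [(i-PrO)Me2SiCH2]2Zn (3 equiv; from ClCH2SiMe2(Oi-Pr), Mg, THF, then ZnCl2, MgCl2 removed with 1,4-dioxane), Ni(cod)2 (20 mol %), spirobiindane-derived phosphoramidite ligand (SIPHOS type, 20 mol %), THF–toluene, 0 °C to rt, syringe-pump addition of 10 (final 2 mM); aq NH4Cl
Reagents that add atoms: bis[(isopropoxydimethylsilyl)methyl]zinc, CC(C)O[Si](C)(C)C[Zn]C[Si](C)(C)OC(C)C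
Why: Zerovalent nickel couples the alkyne and the aldehyde of 10 oxidatively to an oxanickelacyclopentene (new C1–C2 bond, nickel on C15 and on the carbonyl oxygen), a silylmethyl group passes from zinc to nickel, and C–C reductive elimination forms C15–C16 on the same side of the former triple bond as C2, after which the zinc alkoxide at C2 displaces isopropoxide at silicon. The closest known reaction types are the nickel-catalysed alkylative three-component coupling of ynals with organozincs and the nickel-catalysed reductive macrocyclisation of ynals. The 14-membered carbocycle closes in the exo mode at the tethered alkyne carbon C1 (14-exo-dig), and the temporary six-membered oxasilacycle closes by 6-exo-tet attack of the C2 oxygen on silicon, a ring that already holds C2, O, C16, C15 and C1 in the cis arrangement of the later dihydrofuran. The new stereocentre C2 (2R) is set under catalyst control by the chiral phosphoramidite on nickel, which selects the aldehyde face in the oxidative cyclisation, while the epoxide six bonds away is expected to add little bias. The step needs bond formation at C1 and not at C15, and carbonyl (1,2) and not conjugate coupling of the enal: the propargylic OTBDPS group makes C15 the more hindered and, by induction, the better nickel-bearing terminus, the β,β-disubstitution of the enal blocks the conjugate pathway, and the silylmethyl group has no β-hydrogen, so the competing reductive pathway is closed.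

Step 10
Reactants: 12 macrobicyclic siloxane
Product: 13 (2R,7R,8R)-17-[(tert-butyldiphenylsilyl)oxy]-7,8-epoxycembra-1(15),3E,11E-triene-2,16-diol (C16 cis to C2)
Conditions: KF, KHCO3, 30% H2O2, THF–MeOH, rt
Reagents that add atoms: hydrogen peroxide, OO
Why: Tamao oxidation, in which hydroperoxide adds to the fluoride-activated silicon and C16 migrates from silicon to oxygen with retention and without allylic transposition, so that hydrolysis releases the ene-1,4-diol with C16 still cis to C2.

Step 11
Reactants: 13 ene-1,4-diol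
Product: 15 (2R,7R,8R)-17-[(tert-butyldiphenylsilyl)oxy]-2,16:7,8-diepoxycembra-1(15),3E,11E-triene, via primary tosylate 14 (not isolated)
Conditions: TsCl (1.1 equiv), Et3N, DMAP (cat.), CH2Cl2, 0 °C to rt
Reagents that add atoms: none
Why: Selective sulfonylation of the unhindered primary allylic hydroxyl followed by intramolecular Williamson etherification (5-exo-tet SN2 at C16 by the C2 hydroxyl) closes the 2,5-dihydrofuran ring, and C2 keeps its configuration because its C–O bond is not broken.

Step 12
Reactants: 15 dihydrofuran TBDPS ether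
Product: 16 (2R,7R,8R)-2,16:7,8-diepoxycembra-1(15),3E,11E-trien-17-ol (deacetyl-lobophynin B)
Conditions: Bu4NF, THF, 0 °C
Reagents that add atoms: none
Why: Fluoride-mediated desilylation of the TBDPS ether under conditions that should leave the epoxide and the dihydrofuran untouched.

Step 13
Reactants: 16 deacetyl-lobophynin B
Product: 17 lobophynin B
Conditions: Ac2O, pyridine, DMAP (cat.), CH2Cl2, 0 °C to rt
Reagents that add atoms: acetic anhydride, CC(=O)OC(C)=O
Why: DMAP-catalysed acetylation (nucleophilic acyl transfer) of the primary allylic alcohol gives the acetate of the target.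

**Compound list**

1 | (2E,6E)-farnesol | CC(C)=CCC/C(C)=C/CC/C(C)=C/CO | starting material
2 | (2E,6E)-farnesyl TBS ether | CC(C)=CCC/C(C)=C/CC/C(C)=C/CO[Si](C)(C)C(C)(C)C | intermediate
3 | (2E,6E,10E)-12-hydroxyfarnesyl TBS ether | OC/C(C)=C/CC/C(C)=C/CC/C(C)=C/CO[Si](C)(C)C(C)(C)C | intermediate
4 | (2E,6E,10E)-12-chlorofarnesyl TBS ether | ClC/C(C)=C/CC/C(C)=C/CC/C(C)=C/CO[Si](C)(C)C(C)(C)C | intermediate
5 | (2E,6R,7R,10E)-12-chloro-6,7-epoxyfarnesyl TBS ether | ClC/C(C)=C/CC[C@@]1(C)O[C@@H]1CC/C(C)=C/CO[Si](C)(C)C(C)(C)C | intermediate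
6 | lithium acetylide of (2E,6R,7R,10E)-1-(TBS-oxy)-6,7-epoxy-3,7,11-trimethylpentadeca-2,10-dien-14-yne | [Li]C#CCC/C(C)=C/CC[C@@]1(C)O[C@@H]1CC/C(C)=C/CO[Si](C)(C)C(C)(C)C | intermediate
7 | (6E,10R,11R,14E)-16-[(tert-butyldimethylsilyl)oxy]-10,11-epoxy-6,10,14-trimethylhexadeca-6,14-dien-2-yn-1-ol | OCC#CCC/C(C)=C/CC[C@@]1(C)O[C@@H]1CC/C(C)=C/CO[Si](C)(C)C(C)(C)C | intermediate
8 | TBDPS ether of 7 (1-OTBDPS, 16-OTBS) | CC(C)(C)[Si](c1ccccc1)(c1ccccc1)OCC#CCC/C(C)=C/CC[C@@]1(C)O[C@@H]1CC/C(C)=C/CO[Si](C)(C)C(C)(C)C | intermediate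
9 | (2E,6R,7R,10E)-16-[(tert-butyldiphenylsilyl)oxy]-6,7-epoxy-3,7,11-trimethylhexadeca-2,10-dien-14-yn-1-ol | CC(C)(C)[Si](c1ccccc1)(c1ccccc1)OCC#CCC/C(C)=C/CC[C@@]1(C)O[C@@H]1CC/C(C)=C/CO | intermediate
10 | (2E,6R,7R,10E)-16-[(tert-butyldiphenylsilyl)oxy]-6,7-epoxy-3,7,11-trimethylhexadeca-2,10-dien-14-ynal | CC(C)(C)[Si](c1ccccc1)(c1ccccc1)OCC#CCC/C(C)=C/CC[C@@]1(C)O[C@@H]1CC/C(C)=C/C=O | intermediate
11 | zinc alkoxide of the open-chain macrocycle: (2R,7R,8R)-cembra-1(15),3E,11E-triene with 7,8-epoxide, C2–O–Zn–CH2SiMe2(Oi-Pr), C16 as CH2SiMe2(Oi-Pr) cis to C2, C17 as CH2OTBDPS | CC(C)O[Si](C)(C)C/C(CO[Si](c1ccccc1)(c1ccccc1)C(C)(C)C)=C1/CC/C(C)=C/CC[C@@]2(C)O[C@@H]2CC/C(C)=C/[C@H]1O[Zn]C[Si](C)(C)OC(C)C | intermediate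
12 | macrobicyclic siloxane: as 11 but with C2–O–SiMe2–C16 closed to a six-membered oxasilacycle | C[Si]1(C)C/C(CO[Si](c2ccccc2)(c2ccccc2)C(C)(C)C)=C2/CC/C(C)=C/CC[C@@]3(C)O[C@@H]3CC/C(C)=C/[C@H]2O1 | intermediate
13 | (2R,7R,8R)-17-[(tert-butyldiphenylsilyl)oxy]-7,8-epoxycembra-1(15),3E,11E-triene-2,16-diol (C16 cis to C2) | OC/C(CO[Si](c1ccccc1)(c1ccccc1)C(C)(C)C)=C1/CC/C(C)=C/CC[C@@]2(C)O[C@@H]2CC/C(C)=C/[C@H]1O | intermediate
14 | 16-O-tosylate of 13 | Cc1ccc(cc1)S(=O)(=O)OC/C(CO[Si](c1ccccc1)(c1ccccc1)C(C)(C)C)=C1/CC/C(C)=C/CC[C@@]2(C)O[C@@H]2CC/C(C)=C/[C@H]1O | intermediate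
15 | (2R,7R,8R)-17-[(tert-butyldiphenylsilyl)oxy]-2,16:7,8-diepoxycembra-1(15),3E,11E-triene | CC(C)(C)[Si](c1ccccc1)(c1ccccc1)OCC1=C2CC/C(C)=C/CC[C@@]3(C)O[C@@H]3CC/C(C)=C/[C@H]2OC1 | intermediate
16 | (2R,7R,8R)-2,16:7,8-diepoxycembra-1(15),3E,11E-trien-17-ol (deacetyl-lobophynin B) | OCC1=C2CC/C(C)=C/CC[C@@]3(C)O[C@@H]3CC/C(C)=C/[C@H]2OC1 | intermediate
17 | lobophynin B | CC(=O)OCC1=C2CC/C(C)=C/CC[C@@]3(C)O[C@@H]3CC/C(C)=C/[C@H]2OC1 | target

**Totals**

Total step count: 13. Longest linear sequence: 13 steps (1 to 17).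

**Steps most likely to fail**

1. Step 9. What may go wrong: oligomerisation may outrun ring closure at the dilution used; the oxidative cyclisation may take place at C15 and give the 15-membered regioisomer; transfer of the silylmethyl group from zinc to nickel may be too slow; or facial control at C2 may be weak, so that the C2 epimer forms. Fallback: the two C–C bonds are made in separate known operations and the ring is closed by a Nozaki–Hiyama–Kishi reaction; it sets out from 7 and returns at 16. Propargylic alcohol 7 is treated with (i-PrO)Me2SiCH2MgCl and catalytic CuI (hydroxyl-directed anti-carbomagnesiation, the carbon group going to C15 and magnesium to C1 within an alkoxide chelate), and the vinylmagnesium species is quenched with I2 to give iodo silane alcohol F1. Tamao oxidation (KF, KHCO3, H2O2) gives iodo diol F2, in which the two hydroxymethyl arms on C15 are equivalent, so the alkene geometry no longer matters. TBDPSCl and imidazole give bis(TBDPS) ether F3, HF·pyridine frees allylic alcohol F4, and MnO2 gives iodo enal F5. CrCl2 with catalytic NiCl2 and a chiral sulfonamide ligand at high dilution should close the 14-membered ring to macrocyclic allylic alcohol F6, with ligand control at C2. Bu4NF gives macrocyclic triol F7, and Mitsunobu cyclodehydration (PPh3, DIAD), in which only the arm cis to C2 can reach the C2 hydroxyl, gives 16.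

2. Step 4. What may go wrong: poor site selectivity, with competing epoxidation of the 2,3-alkene whose allylic silyloxy group deactivates it only moderately, or double epoxidation. Fallback: the silyl ether is replaced by the more strongly deactivating acetate during the oxidation steps; it sets out from 1 and returns at 5. Alcohol 1 is acetylated (Ac2O, pyridine) to (2E,6E)-farnesyl acetate F8, SeO2 and t-BuOOH give 12-hydroxyfarnesyl acetate F9, and NCS with Me2S gives 12-chlorofarnesyl acetate F10. Shi epoxidation, now with both flanking alkenes carrying strongly withdrawing allylic groups, gives epoxy chloro acetate F11. i-Bu2AlH at −78 °C removes the acetate to give epoxy chloro alcohol F12, and TBSCl with imidazole gives 5.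

3. Step 11. What may go wrong: sulfonylation of the wrong hydroxyl, chloride exchange without ring closure, or ionisation of the doubly allylic C2–O bond with loss of configuration or elimination. Fallback: neutral redox-condensation activation in place of a sulfonate; it sets out from 13 and returns at 15. Mitsunobu cyclodehydration (PPh3, DIAD, THF, 0 °C) converts the primary hydroxyl into an alkoxyphosphonium ion that the C2 hydroxyl displaces in the same 5-exo-tet sense; no new compound is formed (F0).

**Further compounds**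

F1 | step 9 | iodo silane alcohol: 7 with C1 bearing iodine and C15 bearing CH2OH (cis to iodine) and CH2SiMe2(Oi-Pr) | CC(C)O[Si](C)(C)C/C(CO)=C(/I)CC/C(C)=C/CC[C@@]1(C)O[C@@H]1CC/C(C)=C/CO[Si](C)(C)C(C)(C)C
F2 | step 9 | iodo diol: C15 bearing two CH2OH groups | OCC(CO)=C(I)CC/C(C)=C/CC[C@@]1(C)O[C@@H]1CC/C(C)=C/CO[Si](C)(C)C(C)(C)C
F3 | step 9 | bis(TBDPS) ether of F2 | CC(C)(C)[Si](c1ccccc1)(c1ccccc1)OCC(CO[Si](c1ccccc1)(c1ccccc1)C(C)(C)C)=C(I)CC/C(C)=C/CC[C@@]1(C)O[C@@H]1CC/C(C)=C/CO[Si](C)(C)C(C)(C)C
F4 | step 9 | allylic alcohol from F3 (TBS removed) | CC(C)(C)[Si](c1ccccc1)(c1ccccc1)OCC(CO[Si](c1ccccc1)(c1ccccc1)C(C)(C)C)=C(I)CC/C(C)=C/CC[C@@]1(C)O[C@@H]1CC/C(C)=C/CO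
F5 | step 9 | iodo enal from F4 | CC(C)(C)[Si](c1ccccc1)(c1ccccc1)OCC(CO[Si](c1ccccc1)(c1ccccc1)C(C)(C)C)=C(I)CC/C(C)=C/CC[C@@]1(C)O[C@@H]1CC/C(C)=C/C=O
F6 | step 9 | macrocyclic allylic alcohol (2R,7R,8R) with C15 bearing two CH2OTBDPS groups | CC(C)(C)[Si](c1ccccc1)(c1ccccc1)OCC(CO[Si](c1ccccc1)(c1ccccc1)C(C)(C)C)=C1CC/C(C)=C/CC[C@@]2(C)O[C@@H]2CC/C(C)=C/[C@H]1O
F7 | step 9 | macrocyclic triol (2R,7R,8R)-7,8-epoxycembra-1(15),3E,11E-triene-2,16,17-triol | OCC(CO)=C1CC/C(C)=C/CC[C@@]2(C)O[C@@H]2CC/C(C)=C/[C@H]1O
F8 | step 4 | (2E,6E)-farnesyl acetate | CC(C)=CCC/C(C)=C/CC/C(C)=C/COC(C)=O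
F9 | step 4 | (2E,6E,10E)-12-hydroxyfarnesyl acetate | OC/C(C)=C/CC/C(C)=C/CC/C(C)=C/COC(C)=O
F10 | step 4 | (2E,6E,10E)-12-chlorofarnesyl acetate | ClC/C(C)=C/CC/C(C)=C/CC/C(C)=C/COC(C)=O
F11 | step 4 | (2E,6R,7R,10E)-12-chloro-6,7-epoxyfarnesyl acetate | ClC/C(C)=C/CC[C@@]1(C)O[C@@H]1CC/C(C)=C/COC(C)=O
F12 | step 4 | (2E,6R,7R,10E)-12-chloro-6,7-epoxyfarnesol | ClC/C(C)=C/CC[C@@]1(C)O[C@@H]1CC/C(C)=C/CO
F0 | step 11 | none | none
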